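## Retrosynthetic overview

1. With benzofuran numbering (O1, C2, C3, C3a, C4–C7, C7a; ring A is the benzo ring): 15 ⇐ 14 by cleavage of six methyl ethers with epimerisation of C2 (cis → trans), and 14 ⇐ 12 + 13 by a Heck reaction at C6–Br.
2. 12 ⇐ 10: the C2–C3 bond is made by oxidising the hydrazone to a diaryldiazomethane and enantioselective 1,5 C–H insertion of its rhodium carbene, which closes the dihydrofuran ring and sets C3 (and, for the time being, C2).
3. 10 ⇐ 9 (transimination) ⇐ 5 + 7 (Grignard addition to the nitrile); 5 ⇐ 1 by two SNAr steps (NaOMe, then the alkoxide of 3).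
4. Enabling feature: C2 is at once benzylic to the 2,4-dioxygenated ring and bound to the ring oxygen O1, so its C–H bond is hydridic, and it lies 1,5 to C3 along C3–C3a–C7a–O1–C2. C3 is a diarylmethine carbon whose carbene has two aryl donors and no β-hydrogen. Ring A is symmetric about its C3a···C6 axis (oxygens on C4 and C7a), so C2 can be re-set by ring opening and re-closure.
5. Ring order: the four benzene rings are bought; the dihydrofuran ring is the only ring formed (step 5).

Key step: step 5

Rh2(PTAD)4 is used as the enantiomer that delivers the 3S configuration in step 5; which of the two does so is not asserted.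

## Route

Step 1
Reactants: 1 4-bromo-2,6-difluorobenzonitrile
Product: 2 4-bromo-2-fluoro-6-methoxybenzonitrile
Conditions: NaOMe (1.05 equiv), THF/MeOH, 0 °C → rt
Reagents that add atoms: sodium methoxide, C[O-].[Na+]
Why: Nucleophilic aromatic substitution (SNAr) of a fluoride ortho to the nitrile through a Meisenheimer-type adduct should stop at mono-substitution, because the first methoxy group deactivates the ring and bromide is a far poorer leaving group in SNAr.

Step 2
Reactants: 2 4-bromo-2-fluoro-6-methoxybenzonitrile; 3 (2,4-dimethoxyphenyl)methanol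
Product: 5 4-bromo-2-[(2,4-dimethoxyphenyl)methoxy]-6-methoxybenzonitrile, via sodium (2,4-dimethoxyphenyl)methanolate 4 (not isolated)
Conditions: 3, NaH, THF/DMF, 0 °C; then 2, 0 → 50 °C
Reagents that add atoms: none
Why: A second SNAr by the benzylic alkoxide at the remaining ortho fluoride, still activated by the nitrile, should install the arm that later supplies C2 and its aryl group, while the aryl bromide and the methyl ether stay inert.

Step 3
Reactants: 5 4-bromo-2-[(2,4-dimethoxyphenyl)methoxy]-6-methoxybenzonitrile; 6 1-bromo-3,5-dimethoxybenzene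
Product: 9 1-{4-bromo-2-[(2,4-dimethoxyphenyl)methoxy]-6-methoxyphenyl}-1-(3,5-dimethoxyphenyl)methanimine, via (3,5-dimethoxyphenyl)magnesium bromide 7 (not isolated), via N-bromomagnesio ketimine 8 (not isolated)
Conditions: 6, Mg, THF, 45 °C; solution of 7 added to 5, CuBr (5 mol %), THF, 60 °C; then H2O, 0 °C
Reagents that add atoms: none
Why: Grignard addition to a nitrile stops at the N-magnesio ketimine (no second addition), is assisted by chelation to the two ortho alkoxy groups and by CuBr, leaves the aryl bromide alone, and gives a hindered diaryl N–H ketimine that should survive a cold aqueous quench without hydrolysis.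

Step 4
Reactants: 9 1-{4-bromo-2-[(2,4-dimethoxyphenyl)methoxy]-6-methoxyphenyl}-1-(3,5-dimethoxyphenyl)methanimine
Product: 10 [{4-bromo-2-[(2,4-dimethoxyphenyl)methoxy]-6-methoxyphenyl}(3,5-dimethoxyphenyl)methylidene]hydrazine (E/Z mixture, of no consequence)
Conditions: N2H4·H2O (10 equiv), AcOH (cat.), EtOH, 80 °C
Reagents that add atoms: hydrazine monohydrate, NN.O
Why: Transimination (addition–elimination at C=N with loss of ammonia) by the alpha-effect nucleophile hydrazine is the classical entry to hindered hydrazones and avoids condensation with a 2,6-dialkoxybenzophenone.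

Step 5
Reactants: 10 [{4-bromo-2-[(2,4-dimethoxyphenyl)methoxy]-6-methoxyphenyl}(3,5-dimethoxyphenyl)methylidene]hydrazine
Product: 12 (2R,3S)-6-bromo-2-(2,4-dimethoxyphenyl)-3-(3,5-dimethoxyphenyl)-4-methoxy-2,3-dihydro-1-benzofuran (2,3-cis), via diaryldiazomethane 11 (not isolated)
Conditions: MnO2 (8 equiv), CH2Cl2, 0 °C, filtration; filtrate added slowly to Rh2(PTAD)4 [dirhodium tetrakis((1-adamantyl)(phthalimido)acetate)] (1 mol %, whichever enantiomer leads to the 3S series), CH2Cl2, 0 °C → rt
Reagents that add atoms: none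
Why: MnO2 dehydrogenates the hydrazone to the diaryldiazomethane 11, which loses N2 on the dirhodium tetracarboxylate (both rhodium atoms divalent) to give a donor/donor rhodium carbene at the future C3; this carbon takes the benzylic, oxygen-bound C–H bond of the ortho OCH2Ar arm (the future C2) in a concerted, hydride-transfer-like three-centre insertion that forms the C2–C3 bond. The closest known reaction type is the enantioselective intramolecular 1,5 C–H insertion of diaryl (donor/donor) rhodium carbenes into benzyl aryl ether C–H bonds, which gives cis-2,3-diaryl-2,3-dihydrobenzofurans. The dihydrofuran ring closes in the 1,5 mode (ring atoms C3–C3a–C7a–O1–C2, the C–C bond being the closing bond), helped by the two ortho oxygens of ring A, which twist this ring out of the carbene plane and hold the arm C–H over the empty carbene orbital. C3 (S) is set by catalyst control, the chiral phthalimido(adamantyl)acetate ligands leaving one face of the carbene open to the C–H bond, and C2 (R) follows from C3 through the geometry of the concerted insertion (aryl groups cis, the kinetic outcome), so only C3 has to be right at this stage. The step needs site selectivity for the arm CH2 over the C–H bonds of the C4 methoxy group and chemoselectivity for insertion over azine formation, carbene dimerisation and attack on the arene of the arm; the CH2 is the most hydridic C–H bond (alpha-oxygen plus 2,4-dimethoxyphenyl), the carbene has no beta-hydrogen and is tamed by two aryl donors, and slow addition keeps the concentration of 11 low.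

Step 6
Reactants: 12 (2R,3S)-6-bromo-2-(2,4-dimethoxyphenyl)-3-(3,5-dimethoxyphenyl)-4-methoxy-2,3-dihydro-1-benzofuran; 13 1-ethenyl-4-methoxybenzene
Product: 14 (2R,3S)-2-(2,4-dimethoxyphenyl)-3-(3,5-dimethoxyphenyl)-4-methoxy-6-[(E)-2-(4-methoxyphenyl)ethenyl]-2,3-dihydro-1-benzofuran
Conditions: Pd(OAc)2 (5 mol %), P(o-tol)3 (12 mol %), Et3N, DMF, 100 °C
Reagents that add atoms: none
Why: In the Heck reaction, oxidative addition of the aryl bromide to zerovalent palladium, syn carbopalladation at the terminal carbon of the styrene and syn beta-hydride elimination should give the E-stilbene, and the basic medium leaves the cis-dihydrobenzofuran untouched.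

Step 7
Reactants: 14 (2R,3S)-2-(2,4-dimethoxyphenyl)-3-(3,5-dimethoxyphenyl)-4-methoxy-6-[(E)-2-(4-methoxyphenyl)ethenyl]-2,3-dihydro-1-benzofuran
Product: 15 (2S,3S)-2-(2,4-dihydroxyphenyl)-3-(3,5-dihydroxyphenyl)-6-[(E)-2-(4-hydroxyphenyl)ethenyl]-2,3-dihydro-1-benzofuran-4-ol
Conditions: BBr3 (15 equiv), CH2Cl2, −78 °C → rt; then H2O, 0 °C
Reagents that add atoms: none
Why: Lewis-acid cleavage of the six aryl methyl ethers by BBr3 is accompanied by acid-mediated epimerisation, in which reversible ionisation of the C2–O1 bond to a benzylic cation (stabilised by the ortho and para oxygens of the C2 aryl group) and re-closure onto either of the two equivalent ortho oxygens of ring A, anti to the C3 aryl group, should give the more stable trans (2S,3S) isomer while C3, never ionised, keeps its configuration.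

## Compound list

1 | 4-bromo-2,6-difluorobenzonitrile | N#Cc1c(F)cc(Br)cc1F | starting material
2 | 4-bromo-2-fluoro-6-methoxybenzonitrile | COc1cc(Br)cc(F)c1C#N | intermediate
3 | (2,4-dimethoxyphenyl)methanol | COc1ccc(CO)c(OC)c1 | starting material
4 | sodium (2,4-dimethoxyphenyl)methanolate (not isolated) | COc1ccc(C[O-])c(OC)c1.[Na+] | intermediate
5 | 4-bromo-2-[(2,4-dimethoxyphenyl)methoxy]-6-methoxybenzonitrile | COc1cc(Br)cc(OCc2ccc(OC)cc2OC)c1C#N | intermediate
6 | 1-bromo-3,5-dimethoxybenzene | COc1cc(Br)cc(OC)c1 | starting material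
7 | (3,5-dimethoxyphenyl)magnesium bromide (not isolated) | COc1cc([Mg]Br)cc(OC)c1 | intermediate
8 | N-bromomagnesio derivative of ketimine 9 (not isolated) | COc1cc(Br)cc(OCc2ccc(OC)cc2OC)c1C(=N[Mg]Br)c1cc(OC)cc(OC)c1 | intermediate
9 | 1-{4-bromo-2-[(2,4-dimethoxyphenyl)methoxy]-6-methoxyphenyl}-1-(3,5-dimethoxyphenyl)methanimine | COc1cc(Br)cc(OCc2ccc(OC)cc2OC)c1C(=N)c1cc(OC)cc(OC)c1 | intermediate
10 | [{4-bromo-2-[(2,4-dimethoxyphenyl)methoxy]-6-methoxyphenyl}(3,5-dimethoxyphenyl)methylidene]hydrazine | COc1cc(Br)cc(OCc2ccc(OC)cc2OC)c1C(=NN)c1cc(OC)cc(OC)c1 | intermediate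
11 | 5-bromo-2-[diazo(3,5-dimethoxyphenyl)methyl]-1-[(2,4-dimethoxyphenyl)methoxy]-3-methoxybenzene (not isolated) | COc1cc(Br)cc(OCc2ccc(OC)cc2OC)c1C(=[N+]=[N-])c1cc(OC)cc(OC)c1 | intermediate
12 | (2R,3S)-6-bromo-2-(2,4-dimethoxyphenyl)-3-(3,5-dimethoxyphenyl)-4-methoxy-2,3-dihydro-1-benzofuran (cis) | Brc1cc(OC)c2c(c1)O[C@@H](c1ccc(OC)cc1OC)[C@H]2c1cc(OC)cc(OC)c1 | intermediate
13 | 1-ethenyl-4-methoxybenzene (4-methoxystyrene) | C=Cc1ccc(OC)cc1 | starting material
14 | (2R,3S)-2-(2,4-dimethoxyphenyl)-3-(3,5-dimethoxyphenyl)-4-methoxy-6-[(E)-2-(4-methoxyphenyl)ethenyl]-2,3-dihydro-1-benzofuran (cis) | COc1ccc(/C=C/c2cc(OC)c3c(c2)O[C@@H](c2ccc(OC)cc2OC)[C@H]3c2cc(OC)cc(OC)c2)cc1 | intermediate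
15 | (2S,3S)-2-(2,4-dihydroxyphenyl)-3-(3,5-dihydroxyphenyl)-6-[(E)-2-(4-hydroxyphenyl)ethenyl]-2,3-dihydro-1-benzofuran-4-ol (trans) | Oc1ccc(/C=C/c2cc(O)c3c(c2)O[C@H](c2ccc(O)cc2O)[C@H]3c2cc(O)cc(O)c2)cc1 | target

## Step count and risks

Total step count: 7. Longest linear sequence: 7 steps (1 → 15).

**Step 5.** The carbene may insert into a C–H bond of the neighbouring C4 methoxy group instead of the arm. This loss of site selectivity is the one selectivity the catalyst cannot enforce, and a bulky catalyst could even favour it. The fallback gives both ortho oxygens of ring A the same arm, so that every 1,5-insertion leads to the same ring. It sets out from 1 and the alkoxide 4 and comes back at 15.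
- Double SNAr of 1 with 2.3 equiv of 4 (THF/DMF, 60 °C) should give the symmetric bis-ether nitrile F1.
- Addition of 7 (CuBr cat., THF, 60 °C) and an aqueous quench should give the bis-ether ketimine F2.
- Transimination with N2H4·H2O should give the bis-ether hydrazone F3.
- MnO2 and then Rh2(PTAD)4 (enantiomer chosen for the 3S configuration) should give, through the bis-ether diazo compound F4, the cis-dihydrobenzofuran that still carries one arm on O4, F5.
- A Heck reaction with 13 should give the arm-bearing stilbene F6.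
- BBr3 with pentamethylbenzene as a non-basic cation scavenger (CH2Cl2, −78 °C → rt) should remove all methyl groups and the surplus arm and epimerise C2, arriving at 15.

**Step 7.** During the long exposure to BBr3 that six ether cleavages need, the electron-rich stilbene may be protonated or bromoborated and oligomerise. The fallback removes the methyl ethers before the alkene is present and finishes under basic conditions. It sets out from 12 and comes back at 15.
- BBr3 (CH2Cl2, −78 → 0 °C) on 12 should give the trans pentaphenol bromide F7, with the same epimerisation at C2.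
- Ac2O in pyridine should give the pentaacetate bromide F8.
- A Heck reaction with 4-acetoxystyrene (Pd(OAc)2, P(o-tol)3, Et3N, DMF, 100 °C) should give the hexaacetate stilbene F9.
- K2CO3 in MeOH under argon, then dilute acid, should remove the acetates and arrive at 15.

**Step 3.** With the hindered, electron-rich nitrile the Grignard reagent may displace an ortho alkoxy group or exchange with the aryl bromide faster than it adds to the C≡N group. The fallback builds the diaryl carbon by addition to an aldehyde. It sets out from 5 and comes back at 10.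
- i-Bu2AlH (toluene, −78 °C, then aqueous tartaric acid) should give the benzaldehyde F10.
- 7 should add at −78 °C to give the racemic diarylcarbinol F11.
- MnO2 (CH2Cl2, rt) should give the diaryl ketone F12.
- Forced condensation with anhydrous hydrazine (n-BuOH, AcOH cat., 120 °C) arrives at 10.

## Further compounds

F1 | step 5 | 4-bromo-2,6-bis[(2,4-dimethoxyphenyl)methoxy]benzonitrile | N#Cc1c(OCc2ccc(OC)cc2OC)cc(Br)cc1OCc1ccc(OC)cc1OC
F2 | step 5 | 1-{4-bromo-2,6-bis[(2,4-dimethoxyphenyl)methoxy]phenyl}-1-(3,5-dimethoxyphenyl)methanimine | N=C(c1cc(OC)cc(OC)c1)c1c(OCc2ccc(OC)cc2OC)cc(Br)cc1OCc1ccc(OC)cc1OC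
F3 | step 5 | [{4-bromo-2,6-bis[(2,4-dimethoxyphenyl)methoxy]phenyl}(3,5-dimethoxyphenyl)methylidene]hydrazine | NN=C(c1cc(OC)cc(OC)c1)c1c(OCc2ccc(OC)cc2OC)cc(Br)cc1OCc1ccc(OC)cc1OC
F4 | step 5 | 5-bromo-2-[diazo(3,5-dimethoxyphenyl)methyl]-1,3-bis[(2,4-dimethoxyphenyl)methoxy]benzene | [N-]=[N+]=C(c1cc(OC)cc(OC)c1)c1c(OCc2ccc(OC)cc2OC)cc(Br)cc1OCc1ccc(OC)cc1OC
F5 | step 5 | (2R,3S)-6-bromo-4-[(2,4-dimethoxyphenyl)methoxy]-2-(2,4-dimethoxyphenyl)-3-(3,5-dimethoxyphenyl)-2,3-dihydro-1-benzofuran | Brc1cc(OCc3ccc(OC)cc3OC)c2c(c1)O[C@@H](c1ccc(OC)cc1OC)[C@H]2c1cc(OC)cc(OC)c1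
F6 | step 5 | (2R,3S)-4-[(2,4-dimethoxyphenyl)methoxy]-2-(2,4-dimethoxyphenyl)-3-(3,5-dimethoxyphenyl)-6-[(E)-2-(4-methoxyphenyl)ethenyl]-2,3-dihydro-1-benzofuran | COc1ccc(/C=C/c2cc(OCc4ccc(OC)cc4OC)c3c(c2)O[C@@H](c2ccc(OC)cc2OC)[C@H]3c2cc(OC)cc(OC)c2)cc1
F7 | step 7 | (2S,3S)-6-bromo-2-(2,4-dihydroxyphenyl)-3-(3,5-dihydroxyphenyl)-2,3-dihydro-1-benzofuran-4-ol | Brc1cc(O)c2c(c1)O[C@H](c1ccc(O)cc1O)[C@H]2c1cc(O)cc(O)c1
F8 | step 7 | (2S,3S)-6-bromo-2-(2,4-diacetoxyphenyl)-3-(3,5-diacetoxyphenyl)-2,3-dihydro-1-benzofuran-4-yl acetate | Brc1cc(OC(C)=O)c2c(c1)O[C@H](c1ccc(OC(C)=O)cc1OC(C)=O)[C@H]2c1cc(OC(C)=O)cc(OC(C)=O)c1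
F9 | step 7 | (2S,3S)-2-(2,4-diacetoxyphenyl)-3-(3,5-diacetoxyphenyl)-6-[(E)-2-(4-acetoxyphenyl)ethenyl]-2,3-dihydro-1-benzofuran-4-yl acetate | CC(=O)Oc1ccc(/C=C/c2cc(OC(C)=O)c3c(c2)O[C@H](c2ccc(OC(C)=O)cc2OC(C)=O)[C@H]3c2cc(OC(C)=O)cc(OC(C)=O)c2)cc1
F10 | step 3 | 4-bromo-2-[(2,4-dimethoxyphenyl)methoxy]-6-methoxybenzaldehyde | COc1cc(Br)cc(OCc2ccc(OC)cc2OC)c1C=O
F11 | step 3 | {4-bromo-2-[(2,4-dimethoxyphenyl)methoxy]-6-methoxyphenyl}(3,5-dimethoxyphenyl)methanol (racemic) | COc1cc(Br)cc(OCc2ccc(OC)cc2OC)c1C(O)c1cc(OC)cc(OC)c1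
F12 | step 3 | {4-bromo-2-[(2,4-dimethoxyphenyl)methoxy]-6-methoxyphenyl}(3,5-dimethoxyphenyl)methanone | COc1cc(Br)cc(OCc2ccc(OC)cc2OC)c1C(=O)c1cc(OC)cc(OC)c1
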